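**Retrosynthetic overview**

1. The strategy rests on C2 of ring C: it is a CH2 bonded only to O1 and to the quaternary carbinol carbon C3, which sits next to the C4 ketone. C2 can therefore start as the methyl carbon of an aryl methyl ether on C8a, with C3/C4 as an aryl 1,2-dione. The C3–C2 bond is made by light-driven hydrogen transfer from that OCH3 to the C3 carbonyl oxygen, followed by biradical coupling.
2. Ring A is built symmetric (2,6-dimethoxy), so either methoxy group can react. The unused one becomes 5-OMe, peri to C4=O; it first anchors a chiral Sc(OTf)3–PyBox Lewis acid and is later the one methyl ether that BCl3 removes.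
3. Dione 12 comes from lithiated, silylated 3,5-dimethoxyphenol and the ring B arylglyoxal, followed by oxidation of the benzoin.
4. Ring B comes from gallacetophenone: O4-prenylation, Claisen rearrangement (C5' 1,1-dimethylallyl group), O4-methylation, silylation, Riley oxidation.
5. Rings A and B are bought as arenes; ring C is the only ring formed (step 9). End game: BCl3, then fluoride.

Key step: step 9

Assumption: the sense of induction of the scandium–PyBox complex in step 9 cannot be predicted with confidence; the ligand enantiomer that gives the 3R product would be fixed in a first screen, and the route is written for it.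

Abbreviations and numbering: TBS = tert-butyldimethylsilyl, TIPS = triisopropylsilyl. Chromanone: O1, C2, C3, C4, C4a, C5–C8, C8a. Ring B: C1'–C6'.

**Route**

Step 1
Reactants: 1 gallacetophenone (1-(2,3,4-trihydroxyphenyl)ethanone); 2 prenyl bromide (1-bromo-3-methylbut-2-ene)
Product: 3 1-[2,3-dihydroxy-4-(3-methylbut-2-enyloxy)phenyl]ethanone
Conditions: Li2CO3 (1.5 equiv), DMF, 50 °C
Reagents that add atoms: none
Why: Williamson etherification, selective for O4 because the 4-OH para to the acetyl group is the most acidic phenol and the 2-OH is hydrogen-bonded to the carbonyl, so a weak carbonate base alkylates only that oxygen.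

Step 2
Reactants: 3 1-[2,3-dihydroxy-4-(3-methylbut-2-enyloxy)phenyl]ethanone
Product: 4 1-[2,3,4-trihydroxy-5-(2-methylbut-3-en-2-yl)phenyl]ethanone
Conditions: PhNEt2, 195 °C, sealed tube, Ar
Reagents that add atoms: none
Why: Aromatic Claisen rearrangement, in which the [3,3] shift delivers the prenyl group with allylic inversion to C5, the only free position ortho to the ether oxygen, and tautomerisation restores the phenol bearing the 1,1-dimethylallyl group.

Step 3
Reactants: 4 1-[2,3,4-trihydroxy-5-(2-methylbut-3-en-2-yl)phenyl]ethanone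
Product: 5 1-[2,3-dihydroxy-4-methoxy-5-(2-methylbut-3-en-2-yl)phenyl]ethanone
Conditions: MeI (1.1 equiv), Li2CO3 (1.2 equiv), DMF, 40 °C
Reagents that add atoms: iodomethane, CI
Why: Regioselective Williamson methylation, since as in step 1 only the para-acyl 4-OH is deprotonated by the weak base and iodomethane is small enough to reach this oxygen beside the tertiary alkyl group.

Step 4
Reactants: 5 1-[2,3-dihydroxy-4-methoxy-5-(2-methylbut-3-en-2-yl)phenyl]ethanone
Product: 6 1-[2,3-bis(tert-butyldimethylsilyloxy)-4-methoxy-5-(2-methylbut-3-en-2-yl)phenyl]ethanone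
Conditions: TBSCl (3 equiv), imidazole (6 equiv), DMAP (cat.), DMF, 45 °C
Reagents that add atoms: tert-butyldimethylsilyl chloride, CC(C)(C)[Si](C)(C)Cl
Why: Imidazole-promoted silyl ether formation, where excess reagent and gentle heating silylate both the 3-OH and the hydrogen-bonded 2-OH, so that no acidic proton remains for the organolithium step.

Step 5
Reactants: 6 1-[2,3-bis(tert-butyldimethylsilyloxy)-4-methoxy-5-(2-methylbut-3-en-2-yl)phenyl]ethanone
Product: 7 2-[2,3-bis(tert-butyldimethylsilyloxy)-4-methoxy-5-(2-methylbut-3-en-2-yl)phenyl]-2-oxoacetaldehyde (ring B arylglyoxal)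
Conditions: SeO2 (1.5 equiv), 1,4-dioxane/H2O (30:1), 95 °C; then toluene azeotrope, used at once
Reagents that add atoms: selenium dioxide, O=[Se]=O
Why: Riley oxidation of the enolisable methyl group of an aryl methyl ketone to the aldehyde, which spares the 1,1-dimethylallyl group because it has no allylic hydrogen.

Step 6
Reactants: 8 3,5-dimethoxyphenol
Product: 9 (3,5-dimethoxyphenoxy)triisopropylsilane
Conditions: TIPSCl, imidazole, DMF, rt
Reagents that add atoms: triisopropylsilyl chloride, CC(C)[Si](Cl)(C(C)C)C(C)C
Why: Silyl ether formation, which masks the phenol with a bulky group that is a poor lithiation director and shields its own two ortho positions.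

Step 7
Reactants: 9 (3,5-dimethoxyphenoxy)triisopropylsilane; 7 ring B arylglyoxal
Product: 11 1-[2,3-bis(tert-butyldimethylsilyloxy)-4-methoxy-5-(2-methylbut-3-en-2-yl)phenyl]-2-[2,6-dimethoxy-4-(triisopropylsilyloxy)phenyl]-2-hydroxyethanone (racemic benzoin), via ring A aryllithium 10 (not isolated)
Conditions: n-BuLi (1.15 equiv), TMEDA, THF, 0 °C; then 7, THF, −78 °C; AcOH quench at −78 °C
Reagents that add atoms: n-butyllithium, [Li]CCCC (supplies the lithium of 10; no atoms in 11)
Why: Directed ortho-lithiation followed by 1,2-addition to an aldehyde, in which both methoxy groups direct n-BuLi to the carbon between them and the aryllithium then attacks the aldehyde carbon of 7, far more electrophilic than the neighbouring hindered aryl ketone, giving a carbinol centre as a racemate that is removed in step 8.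

Step 8
Reactants: 11 racemic benzoin
Product: 12 1-[2,3-bis(tert-butyldimethylsilyloxy)-4-methoxy-5-(2-methylbut-3-en-2-yl)phenyl]-2-[2,6-dimethoxy-4-(triisopropylsilyloxy)phenyl]ethane-1,2-dione
Conditions: Dess–Martin periodinane (1.3 equiv), CH2Cl2, 0 °C to rt, dark
Reagents that add atoms: none
Why: Dess–Martin oxidation of the secondary α-hydroxy ketone to the 1,2-dione under neutral conditions that leave aryl silyl ethers and the monosubstituted alkene untouched, and any benzoin tautomer present converges on the same dione.

Step 9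
Reactants: 12 ring A–ring B 1,2-dione
Product: 14 (3R)-3-[2,3-bis(tert-butyldimethylsilyloxy)-4-methoxy-5-(2-methylbut-3-en-2-yl)phenyl]-3-hydroxy-5-methoxy-7-(triisopropylsilyloxy)chroman-4-one, via triplet 1,6-biradical 13 (not isolated)
Conditions: Sc(OTf)3 (1.1 equiv), 2,6-bis(4-tert-butyl-4,5-dihydrooxazol-2-yl)pyridine (t-Bu-PyBox, 1.2 equiv, enantiomer giving 3R), 4 Å MS, degassed CH2Cl2, −40 °C, 427 nm LEDs, Ar; aq. NaHCO3 work-up
Reagents that add atoms: none
Why: Proposed new method: 427 nm light excites the yellow 1,2-dione of 12 to its n,π* triplet while the scandium–PyBox Lewis acid sits in the six-membered chelate formed by the C4 carbonyl oxygen and one ortho methoxy oxygen of ring A, so that the free C3 carbonyl oxygen, held transoid to C4=O, reaches the other methoxy group and takes a hydrogen atom from it by 1,7-transfer to give 1,6-biradical 13 (a C3 ketyl radical conjugated with C4=O and an aryl–O–CH2 radical). After intersystem crossing the two radical centres combine, which closes ring C as a six-membered ring through the new C3–C2 bond (radical–radical coupling, no Baldwin constraint) and delivers the tertiary C3 alcohol directly. The closest known reactions are the racemic Norrish–Yang-type photocyclisation of 1-(2-alkoxyphenyl)-1,2-diones to 3-hydroxychroman-4-ones and the control of triplet photoreactions of chelating ortho-oxygenated aryl ketones by chiral scandium–PyBox complexes; their combination into an enantioselective hydrogen-abstraction cyclisation is not known. C3 is the only new stereocentre and is set in the coupling event by the ligand on scandium, whose tert-butyl group should cover one face of the flat ring A/C4=O chelate and force the bulky ring B aryl group of the ketyl radical onto the open face (sense of induction to be established as stated above). The step needs six-ring coupling at C3 in place of five-ring coupling at C4, which the bound scandium secures by occupying the C4 oxygen lone pair so that only the C3 oxygen can abstract, and it needs abstraction from OCH3 alone, which is secured because the only other C–H bonds near the dione are unactivated Si–CH3 bonds on ring B, the vinyl group carries no allylic hydrogen, and the chromanone product does not absorb at 427 nm. A chelate spanning both carbonyl oxygens is avoided on purpose, since a cisoid dione would turn the C3 oxygen away from ring A and stop the six-ring pathway.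

Step 10
Reactants: 14 (3R)-5-O-methyl tris-silyl chromanone
Product: 15 (3R)-3-[2,3-bis(tert-butyldimethylsilyloxy)-4-methoxy-5-(2-methylbut-3-en-2-yl)phenyl]-3,5-dihydroxy-7-(triisopropylsilyloxy)chroman-4-one
Conditions: BCl3 (3 equiv), CH2Cl2, −78 to −20 °C; H2O
Reagents that add atoms: none
Why: Chelation-controlled ether cleavage, in which boron bridges the C4 carbonyl oxygen and the peri 5-OMe oxygen and chloride removes that methyl group, while the unchelated 4'-OMe and the aryl silyl ethers should persist at low temperature and C3 should not ionise because the cation would lie next to the carbonyl.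

Step 11
Reactants: 15 (3R)-5-hydroxy tris-silyl chromanone
Product: 16 (3R)-3-[2,3-dihydroxy-4-methoxy-5-(2-methylbut-3-en-2-yl)phenyl]-3,5,7-trihydroxychroman-4-one (CNP0205426.1)
Conditions: TBAF (3.5 equiv), AcOH (4 equiv), THF, 0 °C, Ar
Reagents that add atoms: none
Why: Fluoride-mediated cleavage of the three aryl silyl ethers, buffered with acetic acid so that the air-sensitive polyphenol and the tertiary α-ketol never meet free base, leaves C3 untouched.

**Compound list**

1 | gallacetophenone, 1-(2,3,4-trihydroxyphenyl)ethanone | CC(=O)c1ccc(O)c(O)c1O | starting material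
2 | prenyl bromide, 1-bromo-3-methylbut-2-ene | CC(C)=CCBr | starting material
3 | 1-[2,3-dihydroxy-4-(3-methylbut-2-enyloxy)phenyl]ethanone | CC(=O)c1ccc(OCC=C(C)C)c(O)c1O | intermediate
4 | 1-[2,3,4-trihydroxy-5-(2-methylbut-3-en-2-yl)phenyl]ethanone | CC(=O)c1cc(C(C)(C)C=C)c(O)c(O)c1O | intermediate
5 | 1-[2,3-dihydroxy-4-methoxy-5-(2-methylbut-3-en-2-yl)phenyl]ethanone | CC(=O)c1cc(C(C)(C)C=C)c(OC)c(O)c1O | intermediate
6 | 1-[2,3-bis(tert-butyldimethylsilyloxy)-4-methoxy-5-(2-methylbut-3-en-2-yl)phenyl]ethanone | CC(=O)c1cc(C(C)(C)C=C)c(OC)c(O[Si](C)(C)C(C)(C)C)c1O[Si](C)(C)C(C)(C)C | intermediate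
7 | 2-[2,3-bis(tert-butyldimethylsilyloxy)-4-methoxy-5-(2-methylbut-3-en-2-yl)phenyl]-2-oxoacetaldehyde (ring B arylglyoxal) | O=CC(=O)c1cc(C(C)(C)C=C)c(OC)c(O[Si](C)(C)C(C)(C)C)c1O[Si](C)(C)C(C)(C)C | intermediate
8 | 3,5-dimethoxyphenol | COc1cc(O)cc(OC)c1 | starting material
9 | (3,5-dimethoxyphenoxy)triisopropylsilane | COc1cc(OC)cc(O[Si](C(C)C)(C(C)C)C(C)C)c1 | intermediate
10 | [2,6-dimethoxy-4-(triisopropylsilyloxy)phenyl]lithium (ring A aryllithium, not isolated) | [Li]c1c(OC)cc(O[Si](C(C)C)(C(C)C)C(C)C)cc1OC | intermediate
11 | 1-[2,3-bis(tert-butyldimethylsilyloxy)-4-methoxy-5-(2-methylbut-3-en-2-yl)phenyl]-2-[2,6-dimethoxy-4-(triisopropylsilyloxy)phenyl]-2-hydroxyethanone (racemic benzoin) | COc1cc(O[Si](C(C)C)(C(C)C)C(C)C)cc(OC)c1C(O)C(=O)c1cc(C(C)(C)C=C)c(OC)c(O[Si](C)(C)C(C)(C)C)c1O[Si](C)(C)C(C)(C)C | intermediate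
12 | 1-[2,3-bis(tert-butyldimethylsilyloxy)-4-methoxy-5-(2-methylbut-3-en-2-yl)phenyl]-2-[2,6-dimethoxy-4-(triisopropylsilyloxy)phenyl]ethane-1,2-dione (key-step precursor) | COc1cc(O[Si](C(C)C)(C(C)C)C(C)C)cc(OC)c1C(=O)C(=O)c1cc(C(C)(C)C=C)c(OC)c(O[Si](C)(C)C(C)(C)C)c1O[Si](C)(C)C(C)(C)C | intermediate
13 | triplet 1,6-biradical: C3 ketyl radical and aryl–O–CH2 radical (not isolated) | [CH2]Oc1cc(O[Si](C(C)C)(C(C)C)C(C)C)cc(OC)c1C(=O)[C](O)c1cc(C(C)(C)C=C)c(OC)c(O[Si](C)(C)C(C)(C)C)c1O[Si](C)(C)C(C)(C)C | intermediate
14 | (3R)-3-[2,3-bis(tert-butyldimethylsilyloxy)-4-methoxy-5-(2-methylbut-3-en-2-yl)phenyl]-3-hydroxy-5-methoxy-7-(triisopropylsilyloxy)chroman-4-one (key-step product) | O=C1c2c(OC)cc(O[Si](C(C)C)(C(C)C)C(C)C)cc2OC[C@]1(O)c1cc(C(C)(C)C=C)c(OC)c(O[Si](C)(C)C(C)(C)C)c1O[Si](C)(C)C(C)(C)C | intermediate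
15 | (3R)-3-[2,3-bis(tert-butyldimethylsilyloxy)-4-methoxy-5-(2-methylbut-3-en-2-yl)phenyl]-3,5-dihydroxy-7-(triisopropylsilyloxy)chroman-4-one | O=C1c2c(O)cc(O[Si](C(C)C)(C(C)C)C(C)C)cc2OC[C@]1(O)c1cc(C(C)(C)C=C)c(OC)c(O[Si](C)(C)C(C)(C)C)c1O[Si](C)(C)C(C)(C)C | intermediate
16 | (3R)-3-[2,3-dihydroxy-4-methoxy-5-(2-methylbut-3-en-2-yl)phenyl]-3,5,7-trihydroxychroman-4-one (CNP0205426.1) | C=CC(C)(C)c1cc([C@@]2(O)COc3cc(O)cc(O)c3C2=O)c(O)c(O)c1OC | target

**Step count and risks**

Total steps: 11. Longest linear sequence: 10 (steps 1–5 and 7–11; step 6 is the one-step ring A branch).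

Steps most likely to fail:

Step 9 (proposed new method). The radical coupling may show little facial discrimination, or unbound dione may react in a racemic background process. Scandium may also bind elsewhere (across the dione or to ring B oxygens) and suppress the hydrogen transfer, or slowly remove silyl groups. The fallback uses known chemistry and sets out from dione 12. Irradiation of 12 alone in degassed benzene at 405–427 nm, the known racemic Norrish–Yang-type photocyclisation of 1-(2-alkoxyphenyl)-1,2-diones, should give racemic 3-[2,3-bis(tert-butyldimethylsilyloxy)-4-methoxy-5-(2-methylbut-3-en-2-yl)phenyl]-3-hydroxy-5-methoxy-7-(triisopropylsilyloxy)chroman-4-one F1. Preparative chromatography on a chiral stationary phase would then separate the 3R enantiomer, which is 14, from the (3S)-enantiomer of 14 F2, which is set aside. The route is rejoined at 14, and the absolute configuration would be assigned by chiroptical comparison or crystallography.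

Step 2. At the temperature needed, the ortho-(1,1-dimethylallyl)phenol may rearrange further (abnormal Claisen), cyclise through the neighbouring 4-OH to a dihydrobenzofuran, or lose the prenyl group, and the free catechol may oxidise. The fallback installs the tertiary allyl group by cross-coupling and sets out from gallacetophenone 1. Methylation at O4 (MeI, Li2CO3, DMF) would give 1-(2,3-dihydroxy-4-methoxyphenyl)ethanone F3. Bis-silylation (TBSCl, imidazole, DMF) would give 1-[2,3-bis(tert-butyldimethylsilyloxy)-4-methoxyphenyl]ethanone F4. Bromination with NBS in MeCN should go to C5 (ortho to OMe, para to the 2-silyloxy group, meta to acetyl) and give 1-[5-bromo-2,3-bis(tert-butyldimethylsilyloxy)-4-methoxyphenyl]ethanone F5. A ligand-controlled, branch-selective Suzuki–Miyaura coupling of F5 with 3,3-dimethylallylboronic acid pinacol ester (Pd(OAc)2, a bulky dialkylbiarylphosphine chosen for γ-selectivity, K3PO4, THF/H2O) would then give 6, where the route is rejoined.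

Step 7. The aryllithium may be quenched by residual glyoxal hydrate, the anhydrous glyoxal may oligomerise, some attack at the ketone may occur, or the alkoxide may trigger silyl migration. The fallback builds the dione by acylation and sets out from ketone 6. SeO2 in pyridine at 90 °C would oxidise the acetyl group to 2-[2,3-bis(tert-butyldimethylsilyloxy)-4-methoxy-5-(2-methylbut-3-en-2-yl)phenyl]-2-oxoacetic acid F6. Oxalyl chloride with catalytic DMF would convert it into 2-[2,3-bis(tert-butyldimethylsilyloxy)-4-methoxy-5-(2-methylbut-3-en-2-yl)phenyl]-2-oxoacetyl chloride F7. Aryllithium 10, made from 9 as in step 7, would be transmetallated with CuBr·SMe2 to [2,6-dimethoxy-4-(triisopropylsilyloxy)phenyl]copper F8. Organocopper reagents acylate at an acid chloride and leave ketones alone, so F8 and F7 should give dione 12 directly, where the route is rejoined, making step 8 unnecessary.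

Further compounds
F1 | step 9 | racemic 3-[2,3-bis(tert-butyldimethylsilyloxy)-4-methoxy-5-(2-methylbut-3-en-2-yl)phenyl]-3-hydroxy-5-methoxy-7-(triisopropylsilyloxy)chroman-4-one | O=C1c2c(OC)cc(O[Si](C(C)C)(C(C)C)C(C)C)cc2OCC1(O)c1cc(C(C)(C)C=C)c(OC)c(O[Si](C)(C)C(C)(C)C)c1O[Si](C)(C)C(C)(C)C
F2 | step 9 | (3S)-enantiomer of 14 | O=C1c2c(OC)cc(O[Si](C(C)C)(C(C)C)C(C)C)cc2OC[C@@]1(O)c1cc(C(C)(C)C=C)c(OC)c(O[Si](C)(C)C(C)(C)C)c1O[Si](C)(C)C(C)(C)C
F3 | step 2 | 1-(2,3-dihydroxy-4-methoxyphenyl)ethanone | CC(=O)c1ccc(OC)c(O)c1O
F4 | step 2 | 1-[2,3-bis(tert-butyldimethylsilyloxy)-4-methoxyphenyl]ethanone | CC(=O)c1ccc(OC)c(O[Si](C)(C)C(C)(C)C)c1O[Si](C)(C)C(C)(C)C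
F5 | step 2 | 1-[5-bromo-2,3-bis(tert-butyldimethylsilyloxy)-4-methoxyphenyl]ethanone | CC(=O)c1cc(Br)c(OC)c(O[Si](C)(C)C(C)(C)C)c1O[Si](C)(C)C(C)(C)C
F6 | step 7 | 2-[2,3-bis(tert-butyldimethylsilyloxy)-4-methoxy-5-(2-methylbut-3-en-2-yl)phenyl]-2-oxoacetic acid | OC(=O)C(=O)c1cc(C(C)(C)C=C)c(OC)c(O[Si](C)(C)C(C)(C)C)c1O[Si](C)(C)C(C)(C)C
F7 | step 7 | 2-[2,3-bis(tert-butyldimethylsilyloxy)-4-methoxy-5-(2-methylbut-3-en-2-yl)phenyl]-2-oxoacetyl chloride | ClC(=O)C(=O)c1cc(C(C)(C)C=C)c(OC)c(O[Si](C)(C)C(C)(C)C)c1O[Si](C)(C)C(C)(C)C
F8 | step 7 | [2,6-dimethoxy-4-(triisopropylsilyloxy)phenyl]copper | [Cu]c1c(OC)cc(O[Si](C(C)C)(C(C)C)C(C)C)cc1OC
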